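## The problem

Atom labels follow the dihydrobenzofuran core: O1, C2, C3, C3a, C4–C7, C7a; C9 is the oxymethyl carbon on C3; ring A is the benzo ring and ring B the guaiacyl ring on C2.

The target is a trans-2-aryl-3-(acyloxymethyl)-2,3-dihydrobenzofuran. Ring A is fused to a five-membered oxacycle; C2 carries ring B, C3 carries C9 as its 4-hydroxybenzoate, C7 a methoxy group and C5 a (Z)-3-oxoprop-1-enyl chain. There are two stereocentres, C2 (S) and C3 (R), adjacent and trans. Either can steer the other in a ring closure because trans is the more stable arrangement, but nothing else in the molecule can fix the absolute configuration, so it must come from a catalyst or an auxiliary.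

The (Z)-enal is the most fragile element. It is conjugated through ring A to O1 in the para position, so acid, base, nucleophilic catalysts and light all offer easy paths to the (E) isomer; it has to appear late and meet few reagents. The aryl ester on C9 cannot survive hydride reductions and must follow the last of them, and the two phenols need protection that comes off without acid or strong base. The C2–O1 bond is a benzylic aryl ether on an electron-rich ring, so quinone-type oxidants and strong Lewis acids are excluded.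

The feature that allows a short, stereocontrolled assembly is that C2 and C3 are neighbouring methines, each bound to exactly one aryl ring, with C3 also holding C9. They map onto the two alkene carbons of a three-carbon alkenyl boronate that already contains C9. Ring B can be added to C2 and ring A to C3 across that alkene in one operation, and the boron left on C2 becomes O1. O1–C7a can then be closed by displacing a fluoride at C7a, activated by a para carbonyl group at C5, the position where the enal must be built.

## Retrosynthesis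

**Phenol protection.** Target 29 is traced to its bis(triisopropylsilyl) ether 28. One buffered fluoride treatment frees both phenols and is the only reagent the finished ester-enal has to meet.

**C9–O acyl bond.** Ester 28 is cut into hydroxy enal 23 and 4-(triisopropylsilyloxy)benzoic acid 26, used as its chloride 27. The ester is placed after every hydride step. The enal is already present in 23 because oxidation distinguishes the allylic from the saturated primary alcohol of diol 22, which an acylation could not do. Protecting the allylic alcohol instead would cost two more steps.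

**Side-chain C=C bond.** Enal 23 comes from diol 22 by allylic oxidation, 22 from hydroxy enoate 21 by 1,2-reduction, and 21 from trityl ether 20. Enoate 20 is cut at its C=C bond to aldehyde 19 by a Z-selective olefination of the Still–Gennari type. No reliable direct Z-selective formyl olefination exists, so the enal level is reached by reduction and re-oxidation. The O9 protecting group is removed at 20 because the enoate is the last intermediate indifferent to acid; the cinnamyl alcohol 22 and enal 23 are not.

**C5 handle.** Aldehyde 19 derives from benzylic alcohol 18 and that from methyl ester 17. The ester is kept until here because it is the group that activates the ring closure.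

**O1–C7a bond.** Dihydrobenzofuran 17 is opened to fluoro alcohol 16; forward, the C2 alkoxide displaces fluoride para to the ester. Closing O1–C2 instead would make C2 the electrophile and put its configuration at risk; this closure touches neither stereocentre. It asks one thing of the substrate: O9 must stay out. A silyl ether on O9 would migrate to the neighbouring C2 alkoxide, and the freed primary alkoxide would close an isomeric five-membered ring on the same carbon. O9 is therefore carried as a trityl ether from the start.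

**C2–O bond.** Alcohol 16 comes from secondary boronate 15 by oxidation with retention.

**C2–ring B and C3–C3a bonds (key disconnection).** Boronate 15 is cut into three achiral pieces: alkenyl boronate 12, aryllithium 13 and triflate 4. Forward, 13 and 12 form ate complex 14, which couples with 4 under chiral palladium catalysis. A stepwise aldol or alkylation sequence would set the two centres separately and need an auxiliary; this cut sets both at once. It requires anti addition across the (E)-alkene, face selection by the ligand, and suppression of direct alkenyl transfer to palladium. The last point decides the boron ligand: a pinacol ester with a β-substituent is prone to direct coupling, so 12 carries the hindered diol 10. A methyl ester rather than a nitrile is kept on 4, because the peroxide oxidation of 15 would hydrate a nitrile.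

**Alkenyl boronate.** Boronate 12 comes from trityl propargyl ether 8 by hydroboration to catechol boronate 11 and exchange with diol 10. Ether 8 comes from propargyl alcohol 7; diol 10 from acenaphthoquinone 9 by double methyl addition.

**Aryllithium.** Aryllithium 13 arises by bromine–lithium exchange from silyl ether 6, made from 4-bromo-2-methoxyphenol 5.

**Triflate.** Triflate 4 comes from phenol 3, and 3 from methyl 4-fluoro-3-methoxybenzoate 1 by C–H borylation (boronate 2) and oxidation. Electrophilic substitution cannot reach this position, which is meta to the methoxy group; a sterically governed borylation can.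

**Acid partner.** Acid 26 comes from 4-hydroxybenzoic acid 24 through bis-silyl compound 25.

## Roads not taken

**Alternative 1:** ring contraction of a flavanone.

- Cut: C3–C3a is made by a 1,2-shift. Flavanone A1 is treated with PhI(OAc)2 and H2SO4 in trimethyl orthoformate; the ring A carbon migrates from C4 to C3, the pyranone contracts, and C4 is expelled as the methyl ester of A2.
- Merits: A1 is available in very few steps by condensation chemistry. One step forms the heterocycle and delivers C9 at the ester level. The bromide at C5 of A2 would allow the side chain to be attached by cross-coupling instead of five redox and olefination steps.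
- Weak points: the absolute configuration rests entirely on A1 being one enantiomer, and its C2 epimerises by reversible ring opening under the strongly acidic conditions of the rearrangement. The oxidant must also choose ring A migration over migration of the C2 aryl group and over plain dehydrogenation. The tosylate is there only to tame ring B.
- Comparison: this road is shorter to the bicyclic core and needs no chiral palladium catalyst. The chosen plan sets against it catalyst control of both centres in one step and no epimerisable intermediate.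

**Alternative 2:** asymmetric Prins reaction of a stilbene.

- Cut: C3–C9 and a C2–O bond are formed when paraformaldehyde and a confined chiral imidodiphosphorimidate acid add across stilbene A3, giving trans-dioxane A4.
- Merits: A3 is a simple Heck or Wittig product. The catalyst is organic, C9 comes from formaldehyde, and the bromide again eases the enal.
- Weak points: the dioxane is not part of the target. It must be opened, the carbonate removed and O1–C2 closed by displacement at C2, so one of the two centres just made is given up and re-made under control of the other. The silyl ether and the carbonate have to survive a very strong Brønsted acid, and a benzylic cation stabilised by ring B threatens the stereospecificity of the addition.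
- Comparison: the materials are cheaper and no organolithium is handled. The chosen plan sets against it that both new centres go unchanged into the target and that the ring is closed two steps after the key step.

**Alternative 3:** oxidative closure through a para-quinone methide.

- Cut: O1–C2 is made last. DDQ oxidises the free guaiacyl unit of diarylpropyl ester A5 to its quinone methide, and the ring A phenol adds to C2 to give A6, trans to the C3 arm.
- Merits: the step is biomimetic and well known in neolignan chemistry. The benzoate is already in place, so the end game is shorter than the one chosen here, and only one stereocentre has to be made beforehand.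
- Weak points: that centre in A5 needs its own asymmetric step. Trans selectivity relies on a kinetic preference, not on mechanism. DDQ meets two phenols in A5, and the product A6, still a free para-alkylphenol, can be oxidised again at C2.
- Comparison: the key step is operationally simpler and better precedented than the conjunctive coupling on this substitution pattern. The chosen plan sets against it relative configuration fixed by stereospecific steps, both centres from one catalytic event, and no oxidant near an electron-rich diphenol.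

Key step: step 7

Assumption: the (Rp,Rp) ligand named in step 7 is taken to give the (1S,2R) boronate 15 by analogy with simpler (E)-alkenyl boronates; if the sense of induction is opposite, the mirror-image ligand is used and nothing else changes.

## Route

Step 1
Reactants: 1 methyl 4-fluoro-3-methoxybenzoate
Product: 3 methyl 4-fluoro-3-hydroxy-5-methoxybenzoate, via aryl pinacol boronate 2 (not isolated)
Conditions: [Ir(cod)OMe]2 (1.5 mol %), 4,4′-di-tert-butyl-2,2′-bipyridine (3 mol %), B2pin2, THF, 80 °C; then KHSO5 (as 2KHSO5·KHSO4·K2SO4), acetone/H2O, rt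
Reagents that add atoms: potassium peroxymonosulfate, [K+].[O-]S(=O)(=O)OO
Why: Iridium-catalysed C–H borylation followed by oxidation of the C–B bond; the C–H between ester and methoxy is blocked and the one ortho to the ester is shielded, so boron (from B2pin2) should enter ortho to the small, acidifying fluorine. Peroxymonosulfate then gives the phenol without touching the ester.

Step 2
Reactants: 3 methyl 4-fluoro-3-hydroxy-5-methoxybenzoate
Product: 4 methyl 4-fluoro-3-methoxy-5-(trifluoromethylsulfonyloxy)benzoate
Conditions: Tf2O, pyridine, CH2Cl2, 0 °C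
Reagents that add atoms: trifluoromethanesulfonic anhydride, O=S(=O)(OS(=O)(=O)C(F)(F)F)C(F)(F)F
Why: Standard O-sulfonylation of a phenol; the electron-poor phenoxide is a good nucleophile towards the anhydride and nothing else in 3 reacts.

Step 3
Reactants: 5 4-bromo-2-methoxyphenol
Product: 6 (4-bromo-2-methoxyphenoxy)triisopropylsilane
Conditions: i-Pr3SiCl, imidazole, DMF, rt
Reagents that add atoms: chlorotriisopropylsilane, CC(C)[Si](Cl)(C(C)C)C(C)C
Why: Imidazole-mediated silylation of a phenol; the triisopropylsilyl ether is chosen because it survives t-BuLi, aqueous perborate, KN(SiMe3)2 and i-Bu2AlH and leaves with fluoride at the end.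

Step 4
Reactants: 7 prop-2-yn-1-ol
Product: 8 (prop-2-ynyloxy)triphenylmethane
Conditions: Ph3CCl, Et3N, DMAP (cat.), CH2Cl2, rt
Reagents that add atoms: chlorotriphenylmethane, ClC(c1ccccc1)(c1ccccc1)c1ccccc1
Why: Tritylation of a primary alcohol through the trityl cation; the trityl ether is achiral, inert to base and organolithium, cannot migrate between oxygens, and is removed by catalytic acid.

Step 5
Reactants: 9 acenaphthylene-1,2-dione
Product: 10 cis-1,2-dimethyl-1,2-dihydroacenaphthylene-1,2-diol
Conditions: AlMe3, toluene, 0 °C to rt; aqueous work-up, recrystallisation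
Reagents that add atoms: trimethylaluminium, C[Al](C)C
Why: Twofold 1,2-addition of methyl to the diketone; the second methyl should enter anti to the bulky aluminium alkoxide formed first, which gives the cis (meso) diol, and crystallisation removes any trans isomer.

Step 6
Reactants: 8 (prop-2-ynyloxy)triphenylmethane; 10 cis-1,2-dimethyl-1,2-dihydroacenaphthylene-1,2-diol
Product: 12 (E)-3-(trityloxy)prop-1-enylboronic acid cis-1,2-dimethylacenaphthene-1,2-diyl ester, via alkenyl catechol boronate 11 (not isolated)
Conditions: catecholborane, Cy2BH (5 mol %), THF, rt; then 10, rt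
Reagents that add atoms: catecholborane, B1Oc2ccccc2O1
Why: Dialkylborane-catalysed syn hydroboration of a terminal alkyne puts boron on the terminal carbon trans to the CH2O group; transesterification of the labile catechol ester with the rigid cis diol then gives the chromatography-stable boronate.

Step 7
Reactants: 12 (E)-3-(trityloxy)prop-1-enylboronic acid cis-1,2-dimethylacenaphthene-1,2-diyl ester; 6 (4-bromo-2-methoxyphenoxy)triisopropylsilane; 4 methyl 4-fluoro-3-methoxy-5-(trifluoromethylsulfonyloxy)benzoate
Product: 15 methyl 3-[(1S,2R)-1-(cis-1,2-dimethylacenaphthene-1,2-diyldioxyboryl)-1-[3-methoxy-4-(triisopropylsilyloxy)phenyl]-3-(trityloxy)propan-2-yl]-4-fluoro-5-methoxybenzoate, via aryllithium 13 (not isolated), via lithium boron ate complex 14 (not isolated)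
Conditions: 6, t-BuLi (2 equiv), Et2O/THF, −78 °C; 12, −78 °C to rt; then Pd(OAc)2 (3 mol %), (Rp,Rp)-1,1′-bis[bis(4-methoxy-3,5-dimethylphenyl)phosphino]-2,2′-bis[(S)-α-(dimethylamino)benzyl]ferrocene (3.6 mol %), KOTf, 4, THF, 60 °C
Reagents that add atoms: none
Why: Palladium-catalysed conjunctive cross-coupling, a known reaction type for β-substituted (E)-alkenyl boronates of this acenaphthenediol with aryl triflates. Aryllithium 13 adds to boron of 12 to give ate complex 14; oxidative addition of zerovalent palladium to 4 gives a cationic arylpalladium species that binds the alkene of 14 and triggers a 1,2-shift of the guaiacyl group from boron to C2 anti to palladium, and reductive elimination then joins C3 to ring A carbon C3a. No ring is closed. Both stereocentres arise here: their relative configuration follows from the (E) geometry combined with the anti metalate shift and retentive reductive elimination, and their absolute configuration from the alkene face selected by the chiral bisphosphine–palladium fragment. The selectivity needed is metalate shift over direct transfer of the alkenyl group from boron to palladium; the methyl and naphthalene groups of the diol shield the boronate oxygens that would have to bridge to palladium, where a pinacol ester with a β-substituent would not. KOTf removes bromide, which would otherwise occupy the site needed for alkene binding. The aryl fluoride and ester of 4 are inert to 14, and the trityloxy group on C9 is too poor a leaving group for β-elimination to compete with reductive elimination.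

Step 8
Reactants: 15 methyl 3-[(1S,2R)-1-(cis-1,2-dimethylacenaphthene-1,2-diyldioxyboryl)-1-[3-methoxy-4-(triisopropylsilyloxy)phenyl]-3-(trityloxy)propan-2-yl]-4-fluoro-5-methoxybenzoate
Product: 16 methyl 4-fluoro-3-[(1S,2R)-1-hydroxy-1-[3-methoxy-4-(triisopropylsilyloxy)phenyl]-3-(trityloxy)propan-2-yl]-5-methoxybenzoate
Conditions: NaBO3·4H2O, THF/H2O, rt
Reagents that add atoms: sodium perborate (NaBO3·4H2O), [Na+].[O-]B1OO1
Why: Oxidation of a secondary alkyl boronate by 1,2-migration of carbon from boron to oxygen, which proceeds with retention at C2. Perborate is mild enough to leave the methyl ester and the aryl silyl ether alone.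

Step 9
Reactants: 16 methyl 4-fluoro-3-[(1S,2R)-1-hydroxy-1-[3-methoxy-4-(triisopropylsilyloxy)phenyl]-3-(trityloxy)propan-2-yl]-5-methoxybenzoate
Product: 17 methyl (2S,3R)-7-methoxy-2-[3-methoxy-4-(triisopropylsilyloxy)phenyl]-3-(trityloxymethyl)-2,3-dihydro-1-benzofuran-5-carboxylate
Conditions: KN(SiMe3)2, THF (0.02 M), 0 °C to rt
Reagents that add atoms: none
Why: Intramolecular nucleophilic aromatic substitution (5-exo addition–elimination through a Meisenheimer intermediate stabilised by the para ester) forms O1–C7a. Neither stereocentre takes part, so the (1S,2R) open chain becomes the trans (2S,3R) ring. The trityl ether cannot migrate to the alkoxide, and dilution disfavours intermolecular ester exchange.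

Step 10
Reactants: 17 methyl (2S,3R)-7-methoxy-2-[3-methoxy-4-(triisopropylsilyloxy)phenyl]-3-(trityloxymethyl)-2,3-dihydro-1-benzofuran-5-carboxylate
Product: 18 [(2S,3R)-7-methoxy-2-[3-methoxy-4-(triisopropylsilyloxy)phenyl]-3-(trityloxymethyl)-2,3-dihydro-1-benzofuran-5-yl]methanol
Conditions: i-Bu2AlH, CH2Cl2, −78 to 0 °C; aqueous potassium sodium tartrate
Reagents that add atoms: none
Why: Hydride reduction of an aryl methyl ester to the benzylic alcohol; trityl and silyl ethers are inert to i-Bu2AlH.

Step 11
Reactants: 18 [(2S,3R)-7-methoxy-2-[3-methoxy-4-(triisopropylsilyloxy)phenyl]-3-(trityloxymethyl)-2,3-dihydro-1-benzofuran-5-yl]methanol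
Product: 19 (2S,3R)-7-methoxy-2-[3-methoxy-4-(triisopropylsilyloxy)phenyl]-3-(trityloxymethyl)-2,3-dihydro-1-benzofuran-5-carbaldehyde
Conditions: MnO2, CH2Cl2, rt
Reagents that add atoms: none
Why: Heterogeneous MnO2 oxidation of an electron-rich benzylic alcohol stops cleanly at the aldehyde under neutral conditions.

Step 12
Reactants: 19 (2S,3R)-7-methoxy-2-[3-methoxy-4-(triisopropylsilyloxy)phenyl]-3-(trityloxymethyl)-2,3-dihydro-1-benzofuran-5-carbaldehyde
Product: 20 methyl (Z)-3-[(2S,3R)-7-methoxy-2-[3-methoxy-4-(triisopropylsilyloxy)phenyl]-3-(trityloxymethyl)-2,3-dihydro-1-benzofuran-5-yl]prop-2-enoate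
Conditions: (CF3CH2O)2P(O)CH2CO2Me, KN(SiMe3)2, 18-crown-6, THF, −78 °C
Reagents that add atoms: methyl bis(2,2,2-trifluoroethyl)phosphonoacetate, COC(=O)CP(=O)(OCC(F)(F)F)OCC(F)(F)F
Why: Still–Gennari olefination; with the trifluoroethyl phosphonate and a crown-separated potassium ion the kinetic adduct eliminates faster than it equilibrates, which sets the (Z) geometry. Aromatic aldehydes are among the most selective substrates.

Step 13
Reactants: 20 methyl (Z)-3-[(2S,3R)-7-methoxy-2-[3-methoxy-4-(triisopropylsilyloxy)phenyl]-3-(trityloxymethyl)-2,3-dihydro-1-benzofuran-5-yl]prop-2-enoate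
Product: 21 methyl (Z)-3-[(2S,3R)-3-(hydroxymethyl)-7-methoxy-2-[3-methoxy-4-(triisopropylsilyloxy)phenyl]-2,3-dihydro-1-benzofuran-5-yl]prop-2-enoate
Conditions: camphorsulfonic acid (cat.), MeOH/CH2Cl2, 0 °C to rt
Reagents that add atoms: none
Why: Acid-catalysed solvolysis of the trityl ether, with the trityl cation trapped by methanol. Methanol matches the methyl ester, and the enoate and aryl silyl ether tolerate catalytic acid, which the later cinnamyl alcohol and enal would not.

Step 14
Reactants: 21 methyl (Z)-3-[(2S,3R)-3-(hydroxymethyl)-7-methoxy-2-[3-methoxy-4-(triisopropylsilyloxy)phenyl]-2,3-dihydro-1-benzofuran-5-yl]prop-2-enoate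
Product: 22 (Z)-3-[(2S,3R)-3-(hydroxymethyl)-7-methoxy-2-[3-methoxy-4-(triisopropylsilyloxy)phenyl]-2,3-dihydro-1-benzofuran-5-yl]prop-2-en-1-ol
Conditions: i-Bu2AlH (excess), CH2Cl2, −78 °C; aqueous potassium sodium tartrate
Reagents that add atoms: none
Why: i-Bu2AlH reduces enoates by 1,2-addition only, so the (Z) alkene is carried over unchanged; the free hydroxyl consumes one extra equivalent.

Step 15
Reactants: 22 (Z)-3-[(2S,3R)-3-(hydroxymethyl)-7-methoxy-2-[3-methoxy-4-(triisopropylsilyloxy)phenyl]-2,3-dihydro-1-benzofuran-5-yl]prop-2-en-1-ol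
Product: 23 (Z)-3-[(2S,3R)-3-(hydroxymethyl)-7-methoxy-2-[3-methoxy-4-(triisopropylsilyloxy)phenyl]-2,3-dihydro-1-benzofuran-5-yl]prop-2-enal
Conditions: MnO2, CH2Cl2, rt, dark
Reagents that add atoms: none
Why: MnO2 oxidises allylic alcohols and leaves saturated primary alcohols alone, so only the side chain reacts. The surface reaction is neutral and normally retains alkene geometry.

Step 16
Reactants: 24 4-hydroxybenzoic acid
Product: 26 4-(triisopropylsilyloxy)benzoic acid, via bis-silylated acid 25 (not isolated)
Conditions: i-Pr3SiCl (2.2 equiv), imidazole, DMF, rt; then K2CO3, THF/MeOH/H2O, 0 °C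
Reagents that add atoms: chlorotriisopropylsilane, CC(C)[Si](Cl)(C(C)C)C(C)C
Why: Silylation of both acidic sites followed by selective hydrolysis of the silyl ester, which is far more labile to mild aqueous base than the aryl silyl ether.

Step 17
Reactants: 23 (Z)-3-[(2S,3R)-3-(hydroxymethyl)-7-methoxy-2-[3-methoxy-4-(triisopropylsilyloxy)phenyl]-2,3-dihydro-1-benzofuran-5-yl]prop-2-enal; 26 4-(triisopropylsilyloxy)benzoic acid
Product: 28 [(2S,3R)-7-methoxy-2-[3-methoxy-4-(triisopropylsilyloxy)phenyl]-5-[(Z)-3-oxoprop-1-enyl]-2,3-dihydro-1-benzofuran-3-yl]methyl 4-(triisopropylsilyloxy)benzoate, via acid chloride 27 (not isolated)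
Conditions: 26, (COCl)2, DMF (cat.), CH2Cl2, 0 °C to rt, evaporate; then 23, pyridine, CH2Cl2, 0 °C
Reagents that add atoms: none
Why: Acyl chloride formation and pyridine-mediated acylation of a primary alcohol. No strongly nucleophilic catalyst is used, because reversible conjugate addition of such a catalyst to the enal would isomerise it to the (E) form.

Step 18
Reactants: 28 [(2S,3R)-7-methoxy-2-[3-methoxy-4-(triisopropylsilyloxy)phenyl]-5-[(Z)-3-oxoprop-1-enyl]-2,3-dihydro-1-benzofuran-3-yl]methyl 4-(triisopropylsilyloxy)benzoate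
Product: 29 [(2S,3R)-2-(4-hydroxy-3-methoxyphenyl)-7-methoxy-5-[(Z)-3-oxoprop-1-enyl]-2,3-dihydro-1-benzofuran-3-yl]methyl 4-hydroxybenzoate
Conditions: Bu4NF, AcOH (1:1), THF, 0 °C
Reagents that add atoms: none
Why: Fluoride cleavage of two aryl silyl ethers, which are the most fluoride-labile silyl ethers. Acetic acid protonates each phenoxide as it forms, so neither the ester nor the (Z)-enal meets a free base.

## Compound list

1 | methyl 4-fluoro-3-methoxybenzoate | COC(=O)c1ccc(F)c(OC)c1 | starting material
2 | methyl 4-fluoro-3-methoxy-5-(4,4,5,5-tetramethyl-1,3,2-dioxaborolan-2-yl)benzoate | COC(=O)c1cc(OC)c(F)c(B2OC(C)(C)C(C)(C)O2)c1 | intermediate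
3 | methyl 4-fluoro-3-hydroxy-5-methoxybenzoate | COC(=O)c1cc(OC)c(F)c(O)c1 | intermediate
4 | methyl 4-fluoro-3-methoxy-5-(trifluoromethylsulfonyloxy)benzoate | COC(=O)c1cc(OC)c(F)c(OS(=O)(=O)C(F)(F)F)c1 | intermediate
5 | 4-bromo-2-methoxyphenol | COc1cc(Br)ccc1O | starting material
6 | (4-bromo-2-methoxyphenoxy)triisopropylsilane | COc1cc(Br)ccc1O[Si](C(C)C)(C(C)C)C(C)C | intermediate
7 | prop-2-yn-1-ol | C#CCO | starting material
8 | (prop-2-ynyloxy)triphenylmethane | C#CCOC(c1ccccc1)(c1ccccc1)c1ccccc1 | intermediate
9 | acenaphthylene-1,2-dione | O=C1C(=O)c2cccc3cccc1c23 | starting material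
10 | cis-1,2-dimethyl-1,2-dihydroacenaphthylene-1,2-diol (meso, 1R,2S) | C[C@@]1(O)c2cccc3cccc(c23)[C@]1(C)O | intermediate
11 | 2-[(E)-3-(trityloxy)prop-1-enyl]-1,3,2-benzodioxaborole | C(/C=C/B1Oc2ccccc2O1)OC(c1ccccc1)(c1ccccc1)c1ccccc1 | intermediate
12 | (E)-3-(trityloxy)prop-1-enylboronic acid cis-1,2-dimethylacenaphthene-1,2-diyl ester | C(/C=C/B1O[C@]2(C)c3cccc4cccc(c34)[C@]2(C)O1)OC(c1ccccc1)(c1ccccc1)c1ccccc1 | intermediate
13 | [3-methoxy-4-(triisopropylsilyloxy)phenyl]lithium | [Li]c1ccc(O[Si](C(C)C)(C(C)C)C(C)C)c(OC)c1 | intermediate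
14 | lithium (cis-1,2-dimethylacenaphthene-1,2-diolato)[3-methoxy-4-(triisopropylsilyloxy)phenyl][(E)-3-(trityloxy)prop-1-enyl]borate (configuration at boron undefined) | [Li+].COc1cc([B-]2(/C=C/COC(c3ccccc3)(c3ccccc3)c3ccccc3)O[C@]3(C)c4cccc5cccc(c45)[C@]3(C)O2)ccc1O[Si](C(C)C)(C(C)C)C(C)C | intermediate
15 | methyl 3-[(1S,2R)-1-(cis-1,2-dimethylacenaphthene-1,2-diyldioxyboryl)-1-[3-methoxy-4-(triisopropylsilyloxy)phenyl]-3-(trityloxy)propan-2-yl]-4-fluoro-5-methoxybenzoate | COc1cc([C@@H](B2O[C@]3(C)c4cccc5cccc(c45)[C@]3(C)O2)[C@@H](COC(c2ccccc2)(c2ccccc2)c2ccccc2)c2cc(C(=O)OC)cc(OC)c2F)ccc1O[Si](C(C)C)(C(C)C)C(C)C | intermediate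
16 | methyl 4-fluoro-3-[(1S,2R)-1-hydroxy-1-[3-methoxy-4-(triisopropylsilyloxy)phenyl]-3-(trityloxy)propan-2-yl]-5-methoxybenzoate | COc1cc([C@@H](O)[C@@H](COC(c2ccccc2)(c2ccccc2)c2ccccc2)c2cc(C(=O)OC)cc(OC)c2F)ccc1O[Si](C(C)C)(C(C)C)C(C)C | intermediate
17 | methyl (2S,3R)-7-methoxy-2-[3-methoxy-4-(triisopropylsilyloxy)phenyl]-3-(trityloxymethyl)-2,3-dihydro-1-benzofuran-5-carboxylate | COc1cc([C@H]2Oc3c(OC)cc(C(=O)OC)cc3[C@@H]2COC(c2ccccc2)(c2ccccc2)c2ccccc2)ccc1O[Si](C(C)C)(C(C)C)C(C)C | intermediate
18 | [(2S,3R)-7-methoxy-2-[3-methoxy-4-(triisopropylsilyloxy)phenyl]-3-(trityloxymethyl)-2,3-dihydro-1-benzofuran-5-yl]methanol | COc1cc([C@H]2Oc3c(OC)cc(CO)cc3[C@@H]2COC(c2ccccc2)(c2ccccc2)c2ccccc2)ccc1O[Si](C(C)C)(C(C)C)C(C)C | intermediate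
19 | (2S,3R)-7-methoxy-2-[3-methoxy-4-(triisopropylsilyloxy)phenyl]-3-(trityloxymethyl)-2,3-dihydro-1-benzofuran-5-carbaldehyde | COc1cc([C@H]2Oc3c(OC)cc(C=O)cc3[C@@H]2COC(c2ccccc2)(c2ccccc2)c2ccccc2)ccc1O[Si](C(C)C)(C(C)C)C(C)C | intermediate
20 | methyl (Z)-3-[(2S,3R)-7-methoxy-2-[3-methoxy-4-(triisopropylsilyloxy)phenyl]-3-(trityloxymethyl)-2,3-dihydro-1-benzofuran-5-yl]prop-2-enoate | COc1cc([C@H]2Oc3c(OC)cc(/C=C\C(=O)OC)cc3[C@@H]2COC(c2ccccc2)(c2ccccc2)c2ccccc2)ccc1O[Si](C(C)C)(C(C)C)C(C)C | intermediate
21 | methyl (Z)-3-[(2S,3R)-3-(hydroxymethyl)-7-methoxy-2-[3-methoxy-4-(triisopropylsilyloxy)phenyl]-2,3-dihydro-1-benzofuran-5-yl]prop-2-enoate | COc1cc([C@H]2Oc3c(OC)cc(/C=C\C(=O)OC)cc3[C@@H]2CO)ccc1O[Si](C(C)C)(C(C)C)C(C)C | intermediate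
22 | (Z)-3-[(2S,3R)-3-(hydroxymethyl)-7-methoxy-2-[3-methoxy-4-(triisopropylsilyloxy)phenyl]-2,3-dihydro-1-benzofuran-5-yl]prop-2-en-1-ol | COc1cc([C@H]2Oc3c(OC)cc(/C=C\CO)cc3[C@@H]2CO)ccc1O[Si](C(C)C)(C(C)C)C(C)C | intermediate
23 | (Z)-3-[(2S,3R)-3-(hydroxymethyl)-7-methoxy-2-[3-methoxy-4-(triisopropylsilyloxy)phenyl]-2,3-dihydro-1-benzofuran-5-yl]prop-2-enal | COc1cc([C@H]2Oc3c(OC)cc(/C=C\C=O)cc3[C@@H]2CO)ccc1O[Si](C(C)C)(C(C)C)C(C)C | intermediate
24 | 4-hydroxybenzoic acid | O=C(O)c1ccc(O)cc1 | starting material
25 | triisopropylsilyl 4-(triisopropylsilyloxy)benzoate | CC(C)[Si](OC(=O)c1ccc(O[Si](C(C)C)(C(C)C)C(C)C)cc1)(C(C)C)C(C)C | intermediate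
26 | 4-(triisopropylsilyloxy)benzoic acid | O=C(O)c1ccc(O[Si](C(C)C)(C(C)C)C(C)C)cc1 | intermediate
27 | 4-(triisopropylsilyloxy)benzoyl chloride | O=C(Cl)c1ccc(O[Si](C(C)C)(C(C)C)C(C)C)cc1 | intermediate
28 | [(2S,3R)-7-methoxy-2-[3-methoxy-4-(triisopropylsilyloxy)phenyl]-5-[(Z)-3-oxoprop-1-enyl]-2,3-dihydro-1-benzofuran-3-yl]methyl 4-(triisopropylsilyloxy)benzoate | COc1cc([C@H]2Oc3c(OC)cc(/C=C\C=O)cc3[C@@H]2COC(=O)c2ccc(O[Si](C(C)C)(C(C)C)C(C)C)cc2)ccc1O[Si](C(C)C)(C(C)C)C(C)C | intermediate
29 | [(2S,3R)-2-(4-hydroxy-3-methoxyphenyl)-7-methoxy-5-[(Z)-3-oxoprop-1-enyl]-2,3-dihydro-1-benzofuran-3-yl]methyl 4-hydroxybenzoate | COc1cc([C@H]2Oc3c(OC)cc(/C=C\C=O)cc3[C@@H]2COC(=O)c2ccc(O)cc2)ccc1O | target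

## Step count and least certain steps

Total: 18 steps. Longest linear sequence: 13 steps (7 → 8 → 12 → 15 → 16 → 17 → 18 → 19 → 20 → 21 → 22 → 23 → 28 → 29; the lines from 1 and from 9 are equally long).

**Step 7 (key step).** The most likely failure is direct transfer of the alkenyl group of 14 to palladium in place of the metalate shift, because the β-substituent slows alkene binding and the ortho-fluorinated arylpalladium species is crowded. Loss of enantioselectivity on this oxygen-rich substrate is the second concern. The fallback replaces catalysis by an auxiliary-controlled syn aldol; it sets out from 4 and 6 and returns at 16.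
- Palladium-catalysed coupling of 4 with BrZnCH2CO2t-Bu (Pd2(dba)3, XPhos, THF) would give tert-butyl 2-[2-fluoro-3-methoxy-5-(methoxycarbonyl)phenyl]acetate F1.
- CF3CO2H would cleave it to 2-[2-fluoro-3-methoxy-5-(methoxycarbonyl)phenyl]acetic acid F2.
- Pivaloyl chloride/Et3N, then lithiated (4S)-4-benzyl-1,3-oxazolidin-2-one, would give the imide methyl 3-[2-[(4S)-4-benzyl-2-oxo-1,3-oxazolidin-3-yl]-2-oxoethyl]-4-fluoro-5-methoxybenzoate F3.
- Lithiation of 6 as in step 7 and a DMF quench would give 3-methoxy-4-(triisopropylsilyloxy)benzaldehyde F4.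
- Enolisation of F3 with Bu2BOTf/i-Pr2NEt and addition of F4 (Evans syn aldol) should give the (2S,3S) adduct methyl 3-[(2S,3S)-1-[(4S)-4-benzyl-2-oxo-1,3-oxazolidin-3-yl]-3-hydroxy-3-[3-methoxy-4-(triisopropylsilyloxy)phenyl]-1-oxopropan-2-yl]-4-fluoro-5-methoxybenzoate F5.
- NaBH4 in THF/H2O would remove the auxiliary reductively, sparing the aryl methyl ester, to give methyl 3-[(1S,2R)-1,3-dihydroxy-1-[3-methoxy-4-(triisopropylsilyloxy)phenyl]propan-2-yl]-4-fluoro-5-methoxybenzoate F6.
- Tritylation of the primary hydroxyl (Ph3CCl, pyridine) gives 16.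

**Step 1.** Borylation at the C–H ortho to the ester may compete with the one ortho to fluorine and leave a regioisomer mixture that is hard to separate. The fallback is a fluorine-directed lithiation, from 1 back to 3. LiOH hydrolysis of 1 gives 4-fluoro-3-methoxybenzoic acid F7. Excess lithium 2,2,6,6-tetramethylpiperidide in THF at −78 °C should metalate the lithium carboxylate at the C–H flanked only by fluorine; B(OMe)3 and then H2O2 would convert the aryllithium into 4-fluoro-3-hydroxy-5-methoxybenzoic acid F8. Esterification with MeOH/H2SO4 gives 3.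

**Step 12.** The electron-rich aldehyde reacts slowly at −78 °C, and erosion of Z-selectivity would leave an (E)-enoate that is hard to remove. The fallback sets the geometry by syn semi-hydrogenation of an alkyne, from 19 back to 22.
- CBr4/PPh3 converts 19 into the dibromoalkene [4-[(2S,3R)-5-(2,2-dibromoethenyl)-7-methoxy-3-(trityloxymethyl)-2,3-dihydro-1-benzofuran-2-yl]-2-methoxyphenoxy]triisopropylsilane F9.
- n-BuLi (2 equiv) and then paraformaldehyde give 3-[(2S,3R)-7-methoxy-2-[3-methoxy-4-(triisopropylsilyloxy)phenyl]-3-(trityloxymethyl)-2,3-dihydro-1-benzofuran-5-yl]prop-2-yn-1-ol F10.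
- Camphorsulfonic acid in MeOH/CH2Cl2 removes the trityl group to give 3-[(2S,3R)-3-(hydroxymethyl)-7-methoxy-2-[3-methoxy-4-(triisopropylsilyloxy)phenyl]-2,3-dihydro-1-benzofuran-5-yl]prop-2-yn-1-ol F11.
- H2 over Pd/CaCO3 poisoned with Pb(OAc)2 and quinoline adds syn and gives 22.

**Step 17.** The enal may isomerise from (Z) to (E) by reversible conjugate addition of pyridine or chloride during the acylation; the MnO2 step before it has the same weakness. The fallback makes the enal after the ester, from 19 back to 28.
- Stork–Zhao olefination of 19 with Ph3P=CHI (from (iodomethyl)triphenylphosphonium iodide and NaN(SiMe3)2, THF, −78 °C) gives [4-[(2S,3R)-5-[(Z)-2-iodoethenyl]-7-methoxy-3-(trityloxymethyl)-2,3-dihydro-1-benzofuran-2-yl]-2-methoxyphenoxy]triisopropylsilane F12.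
- Camphorsulfonic acid in MeOH/CH2Cl2 gives [(2S,3R)-5-[(Z)-2-iodoethenyl]-7-methoxy-2-[3-methoxy-4-(triisopropylsilyloxy)phenyl]-2,3-dihydro-1-benzofuran-3-yl]methanol F13.
- Acylation with 27 (pyridine, DMAP, harmless without an enal) gives [(2S,3R)-5-[(Z)-2-iodoethenyl]-7-methoxy-2-[3-methoxy-4-(triisopropylsilyloxy)phenyl]-2,3-dihydro-1-benzofuran-3-yl]methyl 4-(triisopropylsilyloxy)benzoate F14.
- Palladium-catalysed reductive carbonylation (Pd(PPh3)4, CO, Bu3SnH, THF) replaces iodine by the formyl group with retention of alkene geometry and gives 28.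

## Further compounds

F1 | step 7 | tert-butyl 2-[2-fluoro-3-methoxy-5-(methoxycarbonyl)phenyl]acetate | COC(=O)c1cc(OC)c(F)c(CC(=O)OC(C)(C)C)c1
F2 | step 7 | 2-[2-fluoro-3-methoxy-5-(methoxycarbonyl)phenyl]acetic acid | COC(=O)c1cc(OC)c(F)c(CC(=O)O)c1
F3 | step 7 | methyl 3-[2-[(4S)-4-benzyl-2-oxo-1,3-oxazolidin-3-yl]-2-oxoethyl]-4-fluoro-5-methoxybenzoate | COC(=O)c1cc(OC)c(F)c(CC(=O)N2C(=O)OC[C@@H]2Cc2ccccc2)c1
F4 | step 7 | 3-methoxy-4-(triisopropylsilyloxy)benzaldehyde | COc1cc(C=O)ccc1O[Si](C(C)C)(C(C)C)C(C)C
F5 | step 7 | methyl 3-[(2S,3S)-1-[(4S)-4-benzyl-2-oxo-1,3-oxazolidin-3-yl]-3-hydroxy-3-[3-methoxy-4-(triisopropylsilyloxy)phenyl]-1-oxopropan-2-yl]-4-fluoro-5-methoxybenzoate | COc1cc([C@@H](O)[C@@H](C(=O)N2C(=O)OC[C@@H]2Cc2ccccc2)c2cc(C(=O)OC)cc(OC)c2F)ccc1O[Si](C(C)C)(C(C)C)C(C)C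
F6 | step 7 | methyl 3-[(1S,2R)-1,3-dihydroxy-1-[3-methoxy-4-(triisopropylsilyloxy)phenyl]propan-2-yl]-4-fluoro-5-methoxybenzoate | COc1cc([C@@H](O)[C@@H](CO)c2cc(C(=O)OC)cc(OC)c2F)ccc1O[Si](C(C)C)(C(C)C)C(C)C
F7 | step 1 | 4-fluoro-3-methoxybenzoic acid | O=C(O)c1ccc(F)c(OC)c1
F8 | step 1 | 4-fluoro-3-hydroxy-5-methoxybenzoic acid | O=C(O)c1cc(O)c(F)c(OC)c1
F9 | step 12 | [4-[(2S,3R)-5-(2,2-dibromoethenyl)-7-methoxy-3-(trityloxymethyl)-2,3-dihydro-1-benzofuran-2-yl]-2-methoxyphenoxy]triisopropylsilane | COc1cc([C@H]2Oc3c(OC)cc(C=C(Br)Br)cc3[C@@H]2COC(c2ccccc2)(c2ccccc2)c2ccccc2)ccc1O[Si](C(C)C)(C(C)C)C(C)C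
F10 | step 12 | 3-[(2S,3R)-7-methoxy-2-[3-methoxy-4-(triisopropylsilyloxy)phenyl]-3-(trityloxymethyl)-2,3-dihydro-1-benzofuran-5-yl]prop-2-yn-1-ol | COc1cc([C@H]2Oc3c(OC)cc(C#CCO)cc3[C@@H]2COC(c2ccccc2)(c2ccccc2)c2ccccc2)ccc1O[Si](C(C)C)(C(C)C)C(C)C
F11 | step 12 | 3-[(2S,3R)-3-(hydroxymethyl)-7-methoxy-2-[3-methoxy-4-(triisopropylsilyloxy)phenyl]-2,3-dihydro-1-benzofuran-5-yl]prop-2-yn-1-ol | COc1cc([C@H]2Oc3c(OC)cc(C#CCO)cc3[C@@H]2CO)ccc1O[Si](C(C)C)(C(C)C)C(C)C
F12 | step 17 | [4-[(2S,3R)-5-[(Z)-2-iodoethenyl]-7-methoxy-3-(trityloxymethyl)-2,3-dihydro-1-benzofuran-2-yl]-2-methoxyphenoxy]triisopropylsilane | COc1cc([C@H]2Oc3c(OC)cc(/C=C\I)cc3[C@@H]2COC(c2ccccc2)(c2ccccc2)c2ccccc2)ccc1O[Si](C(C)C)(C(C)C)C(C)C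
F13 | step 17 | [(2S,3R)-5-[(Z)-2-iodoethenyl]-7-methoxy-2-[3-methoxy-4-(triisopropylsilyloxy)phenyl]-2,3-dihydro-1-benzofuran-3-yl]methanol | COc1cc([C@H]2Oc3c(OC)cc(/C=C\I)cc3[C@@H]2CO)ccc1O[Si](C(C)C)(C(C)C)C(C)C
F14 | step 17 | [(2S,3R)-5-[(Z)-2-iodoethenyl]-7-methoxy-2-[3-methoxy-4-(triisopropylsilyloxy)phenyl]-2,3-dihydro-1-benzofuran-3-yl]methyl 4-(triisopropylsilyloxy)benzoate | COc1cc([C@H]2Oc3c(OC)cc(/C=C\I)cc3[C@@H]2COC(=O)c2ccc(O[Si](C(C)C)(C(C)C)C(C)C)cc2)ccc1O[Si](C(C)C)(C(C)C)C(C)C
A1 | alternative 1 | (2S)-6-bromo-8-methoxy-2-[3-methoxy-4-(tosyloxy)phenyl]-2,3-dihydro-4H-chromen-4-one | COc1cc([C@@H]2CC(=O)c3cc(Br)cc(OC)c3O2)ccc1OS(=O)(=O)c1ccc(C)cc1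
A2 | alternative 1 | methyl (2S,3S)-5-bromo-7-methoxy-2-[3-methoxy-4-(tosyloxy)phenyl]-2,3-dihydro-1-benzofuran-3-carboxylate (trans) | COc1cc([C@H]2Oc3c(OC)cc(Br)cc3[C@@H]2C(=O)OC)ccc1OS(=O)(=O)c1ccc(C)cc1
A3 | alternative 2 | allyl 4-bromo-2-methoxy-6-[(E)-2-[3-methoxy-4-(triisopropylsilyloxy)phenyl]ethenyl]phenyl carbonate | COc1cc(/C=C/c2cc(Br)cc(OC)c2OC(=O)OCC=C)ccc1O[Si](C(C)C)(C(C)C)C(C)C
A4 | alternative 2 | allyl 4-bromo-2-methoxy-6-[(4R,5R)-4-[3-methoxy-4-(triisopropylsilyloxy)phenyl]-1,3-dioxan-5-yl]phenyl carbonate (trans) | COc1cc([C@@H]2OCOC[C@H]2c3cc(Br)cc(OC)c3OC(=O)OCC=C)ccc1O[Si](C(C)C)(C(C)C)C(C)C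
A5 | alternative 3 | (2R)-2-(5-bromo-2-hydroxy-3-methoxyphenyl)-3-(4-hydroxy-3-methoxyphenyl)propyl 4-(triisopropylsilyloxy)benzoate | COc1cc(C[C@@H](COC(=O)c2ccc(O[Si](C(C)C)(C(C)C)C(C)C)cc2)c2cc(Br)cc(OC)c2O)ccc1O
A6 | alternative 3 | [(2S,3R)-5-bromo-2-(4-hydroxy-3-methoxyphenyl)-7-methoxy-2,3-dihydro-1-benzofuran-3-yl]methyl 4-(triisopropylsilyloxy)benzoate | COc1cc([C@H]2Oc3c(OC)cc(Br)cc3[C@@H]2COC(=O)c2ccc(O[Si](C(C)C)(C(C)C)C(C)C)cc2)ccc1O
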